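**Plan**

1. The last cut removes the two Si–O bonds of a temporary diisopropylsilylene bridge. Before it, arene bonds C1–C2 and C5–C6 are cut (C1 = carbon bearing carbinol C8, C2 = phenol carbon, C4 = methyl carbon), giving a 3-oxy-5-methyl-2-pyrone and a terminal alkyne, with CO2 returned.
2. The enabling feature is that the C2 oxygen and C8 on C1 are ortho neighbours. An O(C2)–Si–O(C8) link closes a six-membered 1,3,2-dioxasiline that holds the alkyne (future C1 and C6) over pyrone carbons 3 and 6; the pyrone already carries oxygen and methyl in the 1,3-relation of the cresol ring.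
3. The bridge is cut into ethynyl carbinol diester 9 and hydroxypyrone 15. Compound 9 goes back through its two ester C–O bonds to an epoxy alcohol and an enynol; 15 goes back through the lactone C–O bond and C3=C4 to 3-ethoxymethacrolein and a methoxyphosphonoacetate.
4. Forward: the chain of 9 is assembled (C–C coupling, epoxidation, two esters), the pyrone ring is made separately, the two are joined through silicon, the carbocycle and the dioxasiline close together in the cycloaddition, and the bridge is removed.
5. Stereochemistry: C8 is set by the Sharpless epoxidation with L-(+)-DIPT together with the order of acyl entry (isobutyrate on the free CH2OH, 2-methylbutanoate by opening the epoxide CH2). The ester stereocentre is bought as (S)-2-methylbutanoic acid.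

Key step: step 10

Assumption: enynol 3 follows the usual facial rule of the titanium–tartrate epoxidation (L-(+)-tartrate giving the S epoxy alcohol, as with 2-methylprop-2-en-1-ol), and phosphonate 11 is taken as a catalogue reagent.

**Route**

Step 1
Reactants: 1 2-bromoprop-2-en-1-ol; 2 ethynyltrimethylsilane
Product: 3 2-methylidene-4-(trimethylsilyl)but-3-yn-1-ol
Conditions: PdCl2(PPh3)2 (2 mol%), CuI (4 mol%), iPr2NH, THF, rt, degassed
Reagents that add atoms: none
Why: Sonogashira coupling; oxidative addition of the vinyl bromide to zerovalent palladium and transmetalation from the copper acetylide are routine for 2-bromoallyl alcohol, and the free hydroxyl is tolerated.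

Step 2
Reactants: 3 2-methylidene-4-(trimethylsilyl)but-3-yn-1-ol
Product: 4 [(2S)-2-[(trimethylsilyl)ethynyl]oxiran-2-yl]methanol
Conditions: Ti(OiPr)4 (10 mol%), L-(+)-DIPT (12 mol%), tBuOOH (isooctane), 4 Å MS, CH2Cl2, −20 °C
Reagents that add atoms: tert-butyl hydroperoxide, CC(C)(C)OO
Why: Katsuki–Sharpless asymmetric epoxidation; the allylic hydroxyl binds the titanium–tartrate complex, which should deliver oxygen to one face of the 1,1-disubstituted alkene and set C8 as S with L-(+)-DIPT, the silyl alkyne being inert to the oxidant.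

Step 3
Reactants: 4 [(2S)-2-[(trimethylsilyl)ethynyl]oxiran-2-yl]methanol; 5 2-methylpropanoic anhydride
Product: 6 [(2R)-2-[(trimethylsilyl)ethynyl]oxiran-2-yl]methyl 2-methylpropanoate
Conditions: (iPrCO)2O, Et3N, DMAP (cat.), CH2Cl2, 0 °C
Reagents that add atoms: none
Why: DMAP-catalysed acylation of the primary alcohol; the epoxide survives amine base at 0 °C and, with no free hydroxyl left, the isobutyrate is fixed on this arm (the descriptor changes to R only through the priority rules).

Step 4
Reactants: 6 [(2R)-2-[(trimethylsilyl)ethynyl]oxiran-2-yl]methyl 2-methylpropanoate; 7 (2S)-2-methylbutanoic acid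
Product: 8 (2S)-2-hydroxy-2-{[(2-methylpropanoyl)oxy]methyl}-4-(trimethylsilyl)but-3-yn-1-yl (2S)-2-methylbutanoate
Conditions: 7 (2 equiv), nBu4NBr (10 mol%), MeCN, 80 °C
Reagents that add atoms: none
Why: Ammonium-halide-catalysed opening of a glycidyl ester by a carboxylic acid (the 1,3-diacylglycerol method); SN2 attack at the unsubstituted CH2 leaves the C8–O bond intact, excess acid keeps the medium non-basic, and the chiral acid reacts as a carboxylate without activation so its α-centre should not epimerise.

Step 5
Reactants: 8 (2S)-2-hydroxy-2-{[(2-methylpropanoyl)oxy]methyl}-4-(trimethylsilyl)but-3-yn-1-yl (2S)-2-methylbutanoate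
Product: 9 (2S)-2-ethynyl-2-hydroxy-3-[(2-methylpropanoyl)oxy]propyl (2S)-2-methylbutanoate
Conditions: nBu4NF, AcOH (1:1.2), THF, 0 °C
Reagents that add atoms: none
Why: Fluoride protodesilylation of the C(sp)–Si bond; acetic acid buffering keeps the tertiary hydroxyl from starting acyl migration between the arms.

Step 6
Reactants: 10 (2E)-3-ethoxy-2-methylprop-2-enal; 11 methyl 2-(dimethoxyphosphoryl)-2-methoxyacetate
Product: 12 methyl (4E)-5-ethoxy-2-methoxy-4-methylpenta-2,4-dienoate (2E/2Z mixture)
Conditions: NaH, THF, 0 °C → rt
Reagents that add atoms: none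
Why: Horner–Wadsworth–Emmons olefination of the vinylogous formate aldehyde; 1,2-addition and irreversible phosphate loss should give the dienoate, whose 2,3-geometry is immaterial because it equilibrates in the next step.

Step 7
Reactants: 12 methyl (4E)-5-ethoxy-2-methoxy-4-methylpenta-2,4-dienoate (2E/2Z mixture)
Product: 14 3-methoxy-5-methyl-2H-pyran-2-one, via dienoic acid 13 (not isolated)
Conditions: LiOH, THF/H2O, 40 °C; 1 M HCl to pH 3 at 0 °C, extraction; then CF3CO2H (anhydrous), CH2Cl2, rt → 40 °C
Reagents that add atoms: LiOH (lithium hydroxide), [Li+].[OH-]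
Why: Saponification followed by acid-mediated lactonisation of a 5-alkoxypenta-2,4-dienoic acid; protonation of the dienyl ether gives an oxocarbenium at C5 that the carboxyl group captures in a six-membered ring before ethanol is lost, and because O3 stays a methyl ether no ketone is freed and furan formation is shut off.

Step 8
Reactants: 14 3-methoxy-5-methyl-2H-pyran-2-one
Product: 15 3-hydroxy-5-methyl-2H-pyran-2-one
Conditions: BBr3, CH2Cl2, −78 → 0 °C; H2O
Reagents that add atoms: none
Why: Boron tribromide ether cleavage, helped by chelation to the neighbouring lactone carbonyl as with ortho-carbonyl aryl methyl ethers, at a temperature where the pyrone ring should stay intact.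

Step 9
Reactants: 9 (2S)-2-ethynyl-2-hydroxy-3-[(2-methylpropanoyl)oxy]propyl (2S)-2-methylbutanoate; 15 3-hydroxy-5-methyl-2H-pyran-2-one
Product: 17 (2S)-2-ethynyl-2-({[(5-methyl-2-oxo-2H-pyran-3-yl)oxy]di(propan-2-yl)silyl}oxy)-3-[(2-methylpropanoyl)oxy]propyl (2S)-2-methylbutanoate, via silyl triflate 16 (not isolated)
Conditions: iPr2Si(OTf)2 (1.05 equiv), 2,6-lutidine, CH2Cl2, −78 → 0 °C; then 15, 0 °C → rt; filtration through Et3N-deactivated silica
Reagents that add atoms: diisopropylsilyl bis(trifluoromethanesulfonate), CC(C)[Si](OS(=O)(=O)C(F)(F)F)(OS(=O)(=O)C(F)(F)F)C(C)C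
Why: Stepwise unsymmetrical silaketal formation; the bis(triflate) should silylate the hindered tertiary propargylic alcohol once (a second tertiary alcohol cannot enter), and the remaining Si–OTf is then displaced by the acidic pyronol, with lutidine and low temperature sparing both esters.

Step 10
Reactants: 17 (2S)-2-ethynyl-2-({[(5-methyl-2-oxo-2H-pyran-3-yl)oxy]di(propan-2-yl)silyl}oxy)-3-[(2-methylpropanoyl)oxy]propyl (2S)-2-methylbutanoate
Product: 19 [(4S)-7-methyl-4-{[(2-methylpropanoyl)oxy]methyl}-2,2-di(propan-2-yl)-4H-1,3,2-benzodioxasilin-4-yl]methyl (2S)-2-methylbutanoate, via bridged bicyclic lactone 18 (not isolated)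
Conditions: o-xylene (0.01 M), BHT (cat.), 150 °C, sealed tube
Reagents that add atoms: none
Why: Heating should fold the terminal alkyne over the pyrone diene (C3=C4–C5=C6) for a concerted thermal [4+2] cycloaddition that joins the internal alkyne carbon to pyrone C3 (arene C1–C2) and the terminal carbon to pyrone C6 (arene C5–C6), giving bridged lactone 18, which aromatises by retro-[4+2] loss of CO2 at the same temperature. The closest known reaction types are the intramolecular 2-pyrone–alkyne Diels–Alder/decarboxylation used for benzannulation and the temporary silicon-tethered (silaketal) Diels–Alder reaction. Two rings close: the carbocycle by the cycloaddition itself and the six-membered 1,3,2-dioxasiline in the fused mode, the four-atom O–Si–O–C8 link joining diene carbon 3 to the internal alkyne carbon. No new stereocentre remains in 19, since the two bridgehead centres of 18 disappear with CO2, and the preset C8 centre lies outside the reacting array and is untouched. Only regiochemistry is required and the tether length fixes it, because the alternative orientation would demand a strained bridged ring; the gem-diisopropyl silicon and quaternary C8 favour the folded rotamer, and neutral heating with the tertiary oxygen silylated excludes acyl migration.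

Step 11
Reactants: 19 [(4S)-7-methyl-4-{[(2-methylpropanoyl)oxy]methyl}-2,2-di(propan-2-yl)-4H-1,3,2-benzodioxasilin-4-yl]methyl (2S)-2-methylbutanoate
Product: 20 (2S)-2-hydroxy-2-(2-hydroxy-4-methylphenyl)-3-[(2-methylpropanoyl)oxy]propyl (2S)-2-methylbutanoate
Conditions: HF·pyridine, pyridine, THF, 0 °C → rt; Me3SiOMe quench
Reagents that add atoms: none
Why: Fluoride cleavage of both Si–O bonds of the silylene acetal under mildly acidic HF·pyridine, where neither ester should migrate to the freed phenol or tertiary hydroxyl, with a non-aqueous quench avoiding basic work-up.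

**Compound list**

1 | 2-bromoprop-2-en-1-ol | OCC(Br)=C | starting material
2 | ethynyltrimethylsilane | C#C[Si](C)(C)C | starting material
3 | 2-methylidene-4-(trimethylsilyl)but-3-yn-1-ol | OCC(=C)C#C[Si](C)(C)C | intermediate
4 | [(2S)-2-[(trimethylsilyl)ethynyl]oxiran-2-yl]methanol | C1[C@@](O1)(CO)C#C[Si](C)(C)C | intermediate
5 | 2-methylpropanoic anhydride | CC(C)C(=O)OC(=O)C(C)C | starting material
6 | [(2R)-2-[(trimethylsilyl)ethynyl]oxiran-2-yl]methyl 2-methylpropanoate | C1[C@@](O1)(COC(=O)C(C)C)C#C[Si](C)(C)C | intermediate
7 | (2S)-2-methylbutanoic acid | CC[C@H](C)C(=O)O | starting material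
8 | (2S)-2-hydroxy-2-{[(2-methylpropanoyl)oxy]methyl}-4-(trimethylsilyl)but-3-yn-1-yl (2S)-2-methylbutanoate | CC[C@H](C)C(=O)OC[C@@](O)(COC(=O)C(C)C)C#C[Si](C)(C)C | intermediate
9 | (2S)-2-ethynyl-2-hydroxy-3-[(2-methylpropanoyl)oxy]propyl (2S)-2-methylbutanoate | CC[C@H](C)C(=O)OC[C@@](O)(COC(=O)C(C)C)C#C | intermediate
10 | (2E)-3-ethoxy-2-methylprop-2-enal (3-ethoxymethacrolein) | CCO/C=C(\C)C=O | starting material
11 | methyl 2-(dimethoxyphosphoryl)-2-methoxyacetate | COC(=O)C(OC)P(=O)(OC)OC | starting material
12 | methyl (4E)-5-ethoxy-2-methoxy-4-methylpenta-2,4-dienoate (2E/2Z mixture) | CCO/C=C(\C)C=C(OC)C(=O)OC | intermediate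
13 | (4E)-5-ethoxy-2-methoxy-4-methylpenta-2,4-dienoic acid (2E/2Z mixture) | CCO/C=C(\C)C=C(OC)C(=O)O | intermediate
14 | 3-methoxy-5-methyl-2H-pyran-2-one | COC1=CC(C)=COC1=O | intermediate
15 | 3-hydroxy-5-methyl-2H-pyran-2-one | OC1=CC(C)=COC1=O | intermediate
16 | (2S)-2-ethynyl-2-({di(propan-2-yl)[(trifluoromethanesulfonyl)oxy]silyl}oxy)-3-[(2-methylpropanoyl)oxy]propyl (2S)-2-methylbutanoate | CC[C@H](C)C(=O)OC[C@@](O[Si](C(C)C)(C(C)C)OS(=O)(=O)C(F)(F)F)(COC(=O)C(C)C)C#C | intermediate
17 | (2S)-2-ethynyl-2-({[(5-methyl-2-oxo-2H-pyran-3-yl)oxy]di(propan-2-yl)silyl}oxy)-3-[(2-methylpropanoyl)oxy]propyl (2S)-2-methylbutanoate | CC[C@H](C)C(=O)OC[C@@](O[Si](C(C)C)(C(C)C)OC1=CC(C)=COC1=O)(COC(=O)C(C)C)C#C | intermediate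
18 | bridged bicyclic lactone from 17 (2-oxabicyclo[2.2.2]octa-5,7-dien-3-one fused to the dioxasiline; both bridgehead epimers) | CC[C@H](C)C(=O)OC[C@]1(COC(=O)C(C)C)O[Si](C(C)C)(C(C)C)OC23C=C(C)C(C=C12)OC3=O | intermediate
19 | [(4S)-7-methyl-4-{[(2-methylpropanoyl)oxy]methyl}-2,2-di(propan-2-yl)-4H-1,3,2-benzodioxasilin-4-yl]methyl (2S)-2-methylbutanoate | CC[C@H](C)C(=O)OC[C@]1(COC(=O)C(C)C)O[Si](C(C)C)(C(C)C)Oc2cc(C)ccc12 | intermediate
20 | (2S)-2-hydroxy-2-(2-hydroxy-4-methylphenyl)-3-[(2-methylpropanoyl)oxy]propyl (2S)-2-methylbutanoate | CC[C@H](C)C(=O)OC[C@@](O)(COC(=O)C(C)C)c1ccc(C)cc1O | target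

**Step count**

Total: 11 steps. Longest linear sequence: 8 steps (steps 1–5, then 9–11); the pyrone branch (steps 6–8) joins at step 9.

**Steps most likely to fail**

1. Step 10. The cycloaddition may be too slow for an unactivated terminal alkyne, so that thermal scission of the pyronyl–O–Si link or decomposition of the pyrone overtakes ring formation. Fallback: a reversible boron template in place of the isolated silaketal. Setting out from 9 and 15, the two would be heated with phenylboronic acid in toluene with azeotropic removal of water to assemble in the flask the mixed boronate (2S)-2-ethynyl-2-({[(5-methyl-2-oxo-2H-pyran-3-yl)oxy](phenyl)boranyl}oxy)-3-[(2-methylpropanoyl)oxy]propyl (2S)-2-methylbutanoate F1. Continued heating of F1 in xylene at 140 °C should let the same cycloaddition and CO2 loss run within the boronate to give [(4S)-7-methyl-4-{[(2-methylpropanoyl)oxy]methyl}-2-phenyl-4H-1,3,2-benzodioxaborinin-4-yl]methyl (2S)-2-methylbutanoate F2. Exchange of F2 with pinacol at room temperature would then free the phenol and the tertiary alcohol, so the route is rejoined at 20. Boronate-tethered Diels–Alder reactions of 3-hydroxy-2-pyrone and diol exchange of cyclic aryl boronates are known chemistry.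

2. Step 7. Partial hydrolysis of the enol ethers during saponification or in wet acid would expose a 1,4-dicarbonyl array and divert material into furan formation, or the 2,3-alkene may fail to isomerise to the geometry needed for closure. Fallback: ring closure by acylation of an enol oxygen instead of by addition of a carboxyl group. Setting out from 12, brief treatment with oxalic acid on wet silica gel in CH2Cl2 should hydrolyse only the terminal ethoxy dienyl ether and give the racemic enal methyl 2-methoxy-4-methyl-5-oxopent-3-enoate F3. DBU in toluene at 80 °C would then convert F3 into its dienolate, whose oxygen attacks the ester with loss of methanol (enol lactonisation, as in pyrone syntheses from 5-oxo-2-enoates), and the route is rejoined at 14.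

3. Step 9. Silylation of the hindered tertiary alcohol by the bis(triflate) may stall, the silyl triflate may activate a neighbouring ester towards migration, and the mixed silaketal may hydrolyse during isolation. Fallback: building the bridge through a hydrosilane. Setting out from 9, chlorodiisopropylsilane (imidazole, DMAP, CH2Cl2) should give (2S)-2-{[di(propan-2-yl)silyl]oxy}-2-ethynyl-3-[(2-methylpropanoyl)oxy]propyl (2S)-2-methylbutanoate F4. N-Bromosuccinimide in CH2Cl2 at 0 °C would convert the Si–H bond of F4 into Si–Br, giving (2S)-2-{[bromodi(propan-2-yl)silyl]oxy}-2-ethynyl-3-[(2-methylpropanoyl)oxy]propyl (2S)-2-methylbutanoate F5. Treating F5 in the same flask with 15 and Et3N gives 17, where the route is rejoined. This hydrosilane/bromosilane sequence is a standard way to unsymmetrical dialkoxysilanes.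

**Further compounds**

F1 | step 10 | (2S)-2-ethynyl-2-({[(5-methyl-2-oxo-2H-pyran-3-yl)oxy](phenyl)boranyl}oxy)-3-[(2-methylpropanoyl)oxy]propyl (2S)-2-methylbutanoate | CC[C@H](C)C(=O)OC[C@@](OB(c1ccccc1)OC2=CC(C)=COC2=O)(COC(=O)C(C)C)C#C
F2 | step 10 | [(4S)-7-methyl-4-{[(2-methylpropanoyl)oxy]methyl}-2-phenyl-4H-1,3,2-benzodioxaborinin-4-yl]methyl (2S)-2-methylbutanoate | CC[C@H](C)C(=O)OC[C@]1(COC(=O)C(C)C)OB(c3ccccc3)Oc2cc(C)ccc12
F3 | step 7 | methyl 2-methoxy-4-methyl-5-oxopent-3-enoate | COC(=O)C(OC)C=C(C)C=O
F4 | step 9 | (2S)-2-{[di(propan-2-yl)silyl]oxy}-2-ethynyl-3-[(2-methylpropanoyl)oxy]propyl (2S)-2-methylbutanoate | CC[C@H](C)C(=O)OC[C@@](O[SiH](C(C)C)C(C)C)(COC(=O)C(C)C)C#C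
F5 | step 9 | (2S)-2-{[bromodi(propan-2-yl)silyl]oxy}-2-ethynyl-3-[(2-methylpropanoyl)oxy]propyl (2S)-2-methylbutanoate | CC[C@H](C)C(=O)OC[C@@](O[Si](Br)(C(C)C)C(C)C)(COC(=O)C(C)C)C#C
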